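Slowness was the subject of the meeting: whether a flask kept cold, where Q works slowly, ends ahead of the hot ones.

all flasks: Q 5 mol%; time 3.0 h
- midnight: Z 0.10 M; D 5.00 equiv (fed, over 2.5 h); the addition at 20 °C, then warmed to 50 °C; the feed brings no volume worth counting
- summer: Z 0.10 M; D 5.00 equiv (fed, over 2.5 h); all else is in the flask from the start; the feed brings no volume worth counting; temperature 50 °C
- dusk: Z 0.10 M; D 5.00 equiv; everything together at the start at 20 °C, warmed to 50 °C at 2.5 h
- dawn: Z 0.10 M (fed, over 2.5 h); D 5.00 equiv; all else is in the flask from the start; the feed brings no volume worth counting; temperature 50 °C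
- spring: Z 0.10 M; D 5.00 equiv; everything together at the start; temperature 50 °C

    Z + D + Q → Z.D + Q, rate k1*[Z]*[D]*[Q]/(1 + ([Z]/sat1)) (sat1 = 42.0 mM, k1 = 39.8 /M²/min, Ea1 = 53.0 kJ/mol)
    2 Q → Q2 (k2 = 1.77 /M/min, Ea2 = 60.0 kJ/mol)
    Z + Z.D → Z.Z.D (k3 = 0.314 /M/min, Ea3 = 63.0 kJ/mol)
    Q → E (k4 = 0.431 /min, Ea4 = 80.0 kJ/mol)
    (constants at 50 °C)

- a species is counted by the Z in it: one Z.Z.D counts as two
- a step written with two of one species runs at k times the square of its concentration and takes two of it each time
- all constants are for 50 °C and move with temperature by the activation energies

* which flask leads in amount of Z.Z.D, in percent of the Z charged ("all alike" within 1.5 percentage points) (midnight / summer / dusk / dawn / spring / all alike)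
* how much Z.Z.D is there at the end, in percent of the Z charged: midnight
* how much Z.Z.D is there at the end, in percent of the Z charged: summer
* how much Z.Z.D is there at the end, in percent of the Z charged: dusk
* how much Z.Z.D is there at the end, in percent of the Z charged: dawn
* how much Z.Z.D is there at the end, in percent of the Z charged: spring

The chair replaced the falling curve of c(Q) by its mean: for a first-order loss, the area under the curve is the starting c(Q) times the lifetime 1/k4. With c(Z) and c(D) held at their charges, she reached 3.82 at 20 °C and 1.37 at 50 °C. This is the turnover budget, a turnover number: the rate of step one per Q, k1·c(Z)·c(D)/(1 + c(Z)/sat1), divided by k4. Cooling raises it by a factor of 2.79, since Q's loss has the larger activation energy.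

A second member objected that Q also goes to Q2. The chair answered that at the start of dusk the step to E uses Q 11 times as fast as the step to Q2, so she left Q2 out. A third member asked about the falling c(Z). I reckoned that with c(Z) held throughout at the level that step one leaves on this budget in dusk, the rate comes out lower by 6.53%, an error she accepted.

The same member then raised the feeds. The lifetime of Q is 2.32 min at 50 °C, far shorter than the feed of 2.5 h, so in summer and dawn the steady feed has delivered 1.55% of its charge after one lifetime of Q. In midnight the cold lifetime of 48.8 min is shorter than the feed too, and she scaled the budget by their ratio, 0.325.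

On the budget we committed to dusk in the lead. My reckoning goes no further than Z.D made in dusk, 19.1% of the Z charged. Z.Z.D counts two, so if every Z.D goes on to Z.Z.D the estimate is 38.2%, and I give no figure for the part reached by the end.

The forecast named dusk, with 6.6% for midnight, 0.2% for summer, 21% for dusk, 0.62% for dawn and 13.1% for spring, on the ground that “Q is the limiter”.

Dusk holds 21.0% of Z.Z.D at 3.00 h, the most of the flasks; at that time midnight holds 6.50%, summer 0.203% and dawn 0.592%. Beside the Z.Z.D of dusk stands 6.46% of Z.D, and after 30.0 h dusk holds 33.9% of Z.Z.D, below the estimated 38.2%. In spring, the budget of 1.37 at a loading of 5 mol% gives an estimate of 13.7% in the same way, and spring holds 13.1% of Z.Z.D at 3.00 h, with 0.0480% of Z.D beside it.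

Its constants are invented; what happens was integrated by code.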